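**Plan**

1. Retrosynthesis (carotenoid numbering): cut C8–C9 first. Then cut C11'=C12' and C11=C12 (both Horner–Wadsworth–Emmons), then C6–C7 and C6'–C7' (both Sonogashira). Both end groups then fall back on one enol triflate from (4R,6R)-actinol, and the chain falls back on the C10 dialdehyde plus a C4 phosphonate.
2. Enabling feature: the (7E,9E)-diene C7=C8–C9(CH3)=C10 hangs on the fully substituted carbinol C6 of ring A and carries only a methyl group on C9. It is therefore the hydrolysis product of a titanacyclopentadiene (Ti, C7, C8, C9, C10) built from a terminal alkyne C7≡C8 and a methyl-capped alkyne C9≡C10, so one event makes the C8–C9 bond and both alkene geometries.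
3. Forward order: the ring A triol is finished at C11 level. Ring C (dihydrofuran O–C5'–C6'=C7'–C8', closed on ring B by allenol cyclisation) is finished at C15 level. C15 aldehyde + C14 phosphonate give the C29 polyenyne, C29 + C11 give the C40 chain, and one desilylation ends the route.
4. Stereochemistry: C3 and C3' come from actinol. C6 is set by hydroxyl-directed epoxidation, and C5 by trans-diaxial hydrolysis with inversion, steered to C5 by the electron-poor ethynyl group. C5' comes from a bromohydrin-derived oxirane anti to the silyloxy group, and C8' from centre-to-axis-to-centre transfer (anti SN2' hydride, then 5-endo cyclisation).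
5. Helpers: the alkyne oxidation level at C7–C8 and C9–C10, four silyl ethers and the titanium ring. All are removed in the last two steps.

Key step: step 19

Remark: ring A is the triol ring C1–C6, ring B the carbocycle C1'–C6', ring C the dihydrofuran. Actinol, trimethylsilylacetylene, (E)-3-methylpent-2-en-4-yn-1-ol, 1-bromobut-2-yne and the C10 dialdehyde are taken as catalogue compounds.

**Steps**

Step 1
Reactants: 1 (4R,6R)-4-hydroxy-2,2,6-trimethylcyclohexanone (actinol)
Product: 2 (4R,6R)-4-(tert-butyldimethylsilyloxy)-2,2,6-trimethylcyclohexanone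
Conditions: TBSCl, imidazole, DMF, rt
Reagents that add atoms: tert-butyldimethylsilyl chloride, CC(C)(C)[Si](C)(C)Cl
Why: Routine silyl ether formation on the only hydroxyl, which leaves the carbinol centre (later C3 and C3') untouched.

Step 2
Reactants: 2 silylated actinol
Product: 4 (4R)-4-(tert-butyldimethylsilyloxy)-2,6,6-trimethylcyclohex-1-en-1-yl triflate, via lithium enolate 3 (not isolated)
Conditions: LiN(iPr)2, THF, -78 °C; then PhNTf2, -78 °C to rt
Reagents that add atoms: N-phenylbis(trifluoromethanesulfonimide), O=S(=O)(N(c1ccccc1)S(=O)(=O)C(F)(F)F)C(F)(F)F; lithium diisopropylamide, [Li]N(C(C)C)C(C)C (lithium stays only in 3)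
Why: Enolate O-triflation; the other alpha carbon is quaternary, so only the C5=C6 enolate can form and the methyl-bearing centre is erased on purpose.

Step 3
Reactants: 4 enol triflate; 5 trimethylsilylacetylene
Product: 6 (1R)-1-(tert-butyldimethylsilyloxy)-3,5,5-trimethyl-4-[(trimethylsilyl)ethynyl]cyclohex-3-ene
Conditions: Pd(PPh3)4 (cat.), CuI (cat.), Et3N, DMF, 50 °C
Reagents that add atoms: none
Why: Sonogashira coupling forms C6–C7, the slim alkyne being a partner that the hindered tetrasubstituted triflate accepts.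

Step 4
Reactants: 6 bis-silylated enyne
Product: 7 (1R)-4-ethynyl-3,5,5-trimethylcyclohex-3-en-1-ol
Conditions: TBAF, THF, 0 °C to rt
Reagents that add atoms: none
Why: Fluoride-mediated desilylation cleaves Si–C(sp) and Si–O together, freeing the terminal alkyne and the 3-OH that directs the next step.

Step 5
Reactants: 7 hydroxy enyne
Product: 8 (1S,3S,6S)-6-ethynyl-1,5,5-trimethyl-7-oxabicyclo[4.1.0]heptan-3-ol (oxirane oxygen cis to 3-OH)
Conditions: VO(acac)2 (cat.), t-BuOOH, toluene, 0 °C to rt
Reagents that add atoms: tert-butyl hydroperoxide, CC(C)(C)OO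
Why: Vanadium-catalysed hydroxyl-directed epoxidation; the homoallylic 3-OH binds the metal peroxide and delivers oxygen to its own face of C5=C6, which sets C6 for good and C5 provisionally.

Step 6
Reactants: 8 syn-epoxide
Product: 9 (1S,2R,4S)-1-ethynyl-2,6,6-trimethylcyclohexane-1,2,4-triol (6-OH cis and 5-OH trans to 3-OH in carotenoid numbering)
Conditions: HClO4 (cat.), THF–H2O, 0 °C
Reagents that add atoms: water, O
Why: Acid-catalysed epoxide hydrolysis; the electron-withdrawing ethynyl group disfavours charge at C6, so water attacks the tertiary C5 from the opposite face in the trans-diaxial mode (inversion at C5, retention at C6).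

Step 7
Reactants: 9 alkyne triol
Product: 10 tris(trimethylsilyl) ether of 9
Conditions: TMSOTf, 2,6-lutidine, CH2Cl2, -78 to 0 °C
Reagents that add atoms: trimethylsilyl triflate, C[Si](C)(C)OS(=O)(=O)C(F)(F)F
Why: Silyl triflate silylation is strong enough for the two hindered tertiary hydroxyls and removes every acidic O–H before the organotitanium step.

Step 8
Reactants: 4 enol triflate; 11 (E)-3-methylpent-2-en-4-yn-1-ol
Product: 12 (2E)-5-[(4R)-4-(tert-butyldimethylsilyloxy)-2,6,6-trimethylcyclohex-1-en-1-yl]-3-methylpent-2-en-4-yn-1-ol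
Conditions: Pd(PPh3)4 (cat.), CuI (cat.), Et3N, DMF, 50 °C
Reagents that add atoms: none
Why: Sonogashira coupling forms C6'–C7' and brings in C7'–C11' with the 9'E alkene already in place; the free primary alcohol is tolerated.

Step 9
Reactants: 12 dienynol
Product: 14 (2E)-5-[(1R,4S,6R)-4-(tert-butyldimethylsilyloxy)-2,2,6-trimethyl-7-oxabicyclo[4.1.0]heptan-1-yl]-3-methylpent-2-en-4-yn-1-ol (oxirane oxygen trans to OTBS), via bromohydrin 13 (not isolated)
Conditions: NBS, DME–H2O, 0 °C, dark; then K2CO3, MeOH, rt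
Reagents that add atoms: water, O; N-bromosuccinimide, O=C1CCC(=O)N1Br (bromine stays only in 13)
Why: Halohydrin route to the epoxide on the face opposite to bromine; bromonium formation is reversible, water opens it only at C5' (remote from the alkynyl group) and only in the trans-diaxial mode that keeps OTBS equatorial, and the 5'-alkoxide then closes the oxirane by intramolecular SN2 at C6'.

Step 10
Reactants: 14 anti-epoxide
Product: 15 (2E)-5-[(2R,4S)-4-(tert-butyldimethylsilyloxy)-2-hydroxy-2,6,6-trimethylcyclohexylidene]-3-methylpenta-2,4-dien-1-ol with (aS) allene axis (H-8' on the face of the C5' methyl group)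
Conditions: CuCl (cat.), IMes·HCl (cat.), NaOtBu (cat.), PMHS, toluene, 0 °C to rt; then aq NaOH
Reagents that add atoms: none
Why: Copper hydride-catalysed SN2' reduction of a propargyl oxirane; hydride enters C8' anti to the breaking C6'–O bond, so the oxirane centre is translated into the allene axis while C5' keeps its oxygen, and silyl ethers formed transiently from PMHS fall off in the basic work-up that TBS survives.

Step 11
Reactants: 15 allenediol
Product: 16 (2E)-3-[(2R,6S,7aR)-6-(tert-butyldimethylsilyloxy)-4,4,7a-trimethyl-2,4,5,6,7,7a-hexahydro-1-benzofuran-2-yl]but-2-en-1-ol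
Conditions: AuCl3 (cat.), THF, rt
Reagents that add atoms: none
Why: Gold-catalysed 5-endo-trig cycloisomerisation of an alpha-hydroxyallene to a 2,5-dihydrofuran with axis-to-centre chirality transfer; O-5' attacks the in-plane lobe at C8', H-8' stays on the methyl face (8'R), and protodeauration puts hydrogen on C7'.

Step 12
Reactants: 16 furanoid C15 alcohol
Product: 17 (2E)-3-[(2R,6S,7aR)-6-(tert-butyldimethylsilyloxy)-4,4,7a-trimethyl-2,4,5,6,7,7a-hexahydro-1-benzofuran-2-yl]but-2-enal
Conditions: MnO2, CH2Cl2, rt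
Reagents that add atoms: none
Why: Neutral allylic oxidation with MnO2 touches only the primary allylic alcohol and leaves the acid-sensitive C8'–O bond alone.

Step 13
Reactants: 18 1-bromobut-2-yne
Product: 19 diethyl but-2-yn-1-ylphosphonate
Conditions: P(OEt)3, neat, 120 °C
Reagents that add atoms: triethyl phosphite, CCOP(OCC)OCC
Why: Michaelis–Arbuzov reaction of a primary propargylic bromide.

Step 14
Reactants: 19 butynylphosphonate; 20 (2E,4E,6E)-2,7-dimethylocta-2,4,6-trienedial (C10 dialdehyde)
Product: 22 (2E,4E,6E,8E)-2,7-dimethyldodeca-2,4,6,8-tetraen-10-ynal, via lithiated phosphonate 21 (not isolated)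
Conditions: n-BuLi, THF, -78 °C; then 20 (3 equiv), -78 to 0 °C
Reagents that add atoms: n-butyllithium, [Li]CCCC (lithium stays only in 21)
Why: Horner–Wadsworth–Emmons olefination forms C11=C12 with the E preference of stabilised phosphonate anions, and the excess of dialdehyde limits it to one end.

Step 15
Reactants: 22 C14 enynal
Product: 23 (2E,4E,6E,8E)-2,7-dimethyldodeca-2,4,6,8-tetraen-10-yn-1-ol
Conditions: NaBH4, MeOH–THF, 0 °C
Reagents that add atoms: none
Why: Borohydride 1,2-reduction of a polyenal leaves the alkenes and the alkyne untouched.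

Step 16
Reactants: 23 C14 alcohol
Product: 24 (2E,4E,6E,8E)-1-bromo-2,7-dimethyldodeca-2,4,6,8-tetraen-10-yne
Conditions: PBr3, Et2O, -10 °C
Reagents that add atoms: phosphorus tribromide, BrP(Br)Br
Why: Bromination of a primary allylic alcohol by way of its phosphite ester (SN2); the fully conjugated primary bromide is also the thermodynamic isomer.

Step 17
Reactants: 24 C14 bromide
Product: 25 diethyl [(2E,4E,6E,8E)-2,7-dimethyldodeca-2,4,6,8-tetraen-10-yn-1-yl]phosphonate
Conditions: P(OEt)3, toluene, 90 °C
Reagents that add atoms: triethyl phosphite, CCOP(OCC)OCC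
Why: Michaelis–Arbuzov reaction of a reactive allylic bromide, as is usual for polyene phosphonates.

Step 18
Reactants: 25 C14 phosphonate; 17 furanoid C15 aldehyde
Product: 27 all-E C29 hexaen-yne CH3–C9≡C10–(C11 to C9')–C8' bearing the silylated rings B and C, via lithiated phosphonate 26 (not isolated)
Conditions: n-BuLi, THF, -78 °C; then 17, -78 to 0 °C
Reagents that add atoms: n-butyllithium, [Li]CCCC (lithium stays only in 26)
Why: Horner–Wadsworth–Emmons olefination forms C11'=C12' E-selectively, and using the furanoid piece as the electrophile avoids a carbanion vinylogous to the C8'–O bond, so C8' is not put at risk.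

Step 19
Reactants: 27 C29 hexaen-yne; 10 trisilylated ethynyl triol
Product: 30 3,5,6-tris-O-trimethylsilyl 3'-O-tert-butyldimethylsilyl ether of the target, via titanacyclopropene 28 (not isolated), via titanacyclopentadiene 29 (not isolated)
Conditions: Ti(OiPr)4, c-C5H9MgCl (2 equiv per Ti), toluene, -78 to -30 °C; then 10, -78 to -30 °C; then H2O
Reagents that add atoms: titanium tetraisopropoxide, CC(C)O[Ti](OC(C)C)(OC(C)C)OC(C)C (titanium and two isopropoxide groups stay only in 28 and 29; the product gains hydrogen only)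
Why: Ti(OiPr)4 and two equivalents of c-C5H9MgCl give a divalent titanium–cyclopentene complex (Kulinkovich-type reagent) that trades its alkene for the only alkyne of 27 to give titanacyclopropene 28, the terminal alkyne of 10 then inserts into the Ti–C9 bond, and water cleaves both Ti–C(sp2) bonds of 29 with retention. The closest known reaction type is the titanium alkoxide-mediated reductive cross-coupling of an internal alkyne with a terminal alkyne to a trisubstituted (E,E)-1,3-diene, which is also used as a fragment union. The only ring closed is the temporary five-membered titanacycle (Ti, C7, C8, C9, C10), formed by migratory insertion and opened again in the quench, so no ring of the target is made here. No stereocentre is created: each alkyne undergoes net cis addition of carbon and hydrogen, which fixes 7E and 9E together with the C8–C9 bond. Regioselectivity is needed on both partners and is secured by the substrate, since the fully substituted C6 of ring A forces C7 next to titanium and leaves the unhindered C8 to bond, while in 28 the small methyl group lets C9 take the crowded inner position and the polyenyl-bearing C10 keeps its Ti–C bond. Chemoselectivity rests on the much higher affinity of divalent titanium for an alkyne than for the chain alkenes or the allylic ether of ring C, on the Ti–C bonds lying in the nodal plane of the polyene, and on the silyl masking of all four hydroxyls.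

Step 20
Reactants: 30 tetrasilyl ether
Product: 31 (3S,5R,6R,3'S,5'R,8'R)-5',8'-epoxy-5,6,5',8'-tetrahydro-β,β-carotene-3,5,6,3'-tetrol (target)
Conditions: TBAF, THF, 0 °C to rt, dark
Reagents that add atoms: none
Why: Fluoride-mediated global desilylation runs without acid, so neither the doubly allylic C8'–O bond nor the tertiary allylic C6–OH can ionise and no stereocentre or alkene is disturbed.

**Compound list**

1 | (4R,6R)-4-hydroxy-2,2,6-trimethylcyclohexanone | O=C1C(C)(C)C[C@H](O)C[C@H]1C | starting material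
2 | (4R,6R)-4-(tert-butyldimethylsilyloxy)-2,2,6-trimethylcyclohexanone | O=C1C(C)(C)C[C@H](O[Si](C)(C)C(C)(C)C)C[C@H]1C | intermediate
3 | lithium enolate of 2 | CC1=C(O[Li])C(C)(C)C[C@H](O[Si](C)(C)C(C)(C)C)C1 | intermediate
4 | (4R)-4-(tert-butyldimethylsilyloxy)-2,6,6-trimethylcyclohex-1-en-1-yl triflate | CC1=C(OS(=O)(=O)C(F)(F)F)C(C)(C)C[C@H](O[Si](C)(C)C(C)(C)C)C1 | intermediate
5 | trimethylsilylacetylene | C#C[Si](C)(C)C | starting material
6 | bis-silylated (R)-enyne | CC1=C(C#C[Si](C)(C)C)C(C)(C)C[C@H](O[Si](C)(C)C(C)(C)C)C1 | intermediate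
7 | (1R)-4-ethynyl-3,5,5-trimethylcyclohex-3-en-1-ol | CC1=C(C#C)C(C)(C)C[C@H](O)C1 | intermediate
8 | (1S,3S,6S)-6-ethynyl-1,5,5-trimethyl-7-oxabicyclo[4.1.0]heptan-3-ol | C#C[C@@]12C(C)(C)C[C@H](O)C[C@]1(C)O2 | intermediate
9 | (1S,2R,4S)-1-ethynyl-2,6,6-trimethylcyclohexane-1,2,4-triol | C#C[C@@]1(O)C(C)(C)C[C@H](O)C[C@@]1(C)O | intermediate
10 | tris(trimethylsilyl) ether of 9 | C#C[C@@]1(O[Si](C)(C)C)C(C)(C)C[C@H](O[Si](C)(C)C)C[C@@]1(C)O[Si](C)(C)C | intermediate
11 | (E)-3-methylpent-2-en-4-yn-1-ol | C#C/C(C)=C/CO | starting material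
12 | C15 dienynol, 3'-OTBS | CC1=C(C#C/C(C)=C/CO)C(C)(C)C[C@H](O[Si](C)(C)C(C)(C)C)C1 | intermediate
13 | trans-diaxial bromohydrin (5'-OH trans to OTBS, 6'-Br cis to OTBS) | OC/C=C(C)/C#C[C@@]1(Br)C(C)(C)C[C@H](O[Si](C)(C)C(C)(C)C)C[C@@]1(C)O | intermediate
14 | C15 alkynyl oxirane, oxygen trans to OTBS | OC/C=C(C)/C#C[C@]12C(C)(C)C[C@H](O[Si](C)(C)C(C)(C)C)C[C@@]1(C)O2 | intermediate
15 | C15 (aS)-vinylallenediol | OC/C=C(C)/C([H])=[C@]=C1C(C)(C)C[C@H](O[Si](C)(C)C(C)(C)C)C[C@@]1(C)O | intermediate
16 | (8'R)-furanoid C15 alcohol | OC/C=C(C)/[C@H]1C=C2C(C)(C)C[C@H](O[Si](C)(C)C(C)(C)C)C[C@@]2(C)O1 | intermediate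
17 | (8'R)-furanoid C15 aldehyde | O=C/C=C(C)/[C@H]1C=C2C(C)(C)C[C@H](O[Si](C)(C)C(C)(C)C)C[C@@]2(C)O1 | intermediate
18 | 1-bromobut-2-yne | CC#CCBr | starting material
19 | diethyl but-2-yn-1-ylphosphonate | CC#CCP(=O)(OCC)OCC | intermediate
20 | (2E,4E,6E)-2,7-dimethylocta-2,4,6-trienedial | O=C/C(C)=C/C=C/C=C(C)/C=O | starting material
21 | lithiated 19 | CC#CC([Li])P(=O)(OCC)OCC | intermediate
22 | (2E,4E,6E,8E)-2,7-dimethyldodeca-2,4,6,8-tetraen-10-ynal | CC#C/C=C/C(C)=C/C=C/C=C(C)/C=O | intermediate
23 | C14 tetraenynol | CC#C/C=C/C(C)=C/C=C/C=C(C)/CO | intermediate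
24 | C14 tetraenynyl bromide | CC#C/C=C/C(C)=C/C=C/C=C(C)/CBr | intermediate
25 | C14 tetraenynyl phosphonate | CC#C/C=C/C(C)=C/C=C/C=C(C)/CP(=O)(OCC)OCC | intermediate
26 | lithiated 25 | CC#C/C=C/C(C)=C/C=C/C=C(C)/C([Li])P(=O)(OCC)OCC | intermediate
27 | all-E C29 hexaen-yne, 3'-OTBS | CC#C/C=C/C(C)=C/C=C/C=C(C)/C=C/C=C(C)/[C@H]1C=C2C(C)(C)C[C@H](O[Si](C)(C)C(C)(C)C)C[C@@]2(C)O1 | intermediate
28 | diisopropoxytitanacyclopropene of 27 (Ti on C9 and C10) | CC1=C(/C=C/C(C)=C/C=C/C=C(C)/C=C/C=C(C)/[C@H]2C=C3C(C)(C)C[C@H](O[Si](C)(C)C(C)(C)C)C[C@@]3(C)O2)[Ti]1(OC(C)C)OC(C)C | intermediate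
29 | diisopropoxytitanacyclopentadiene (Ti, C7, C8, C9, C10) | CC1=C(/C=C/C(C)=C/C=C/C=C(C)/C=C/C=C(C)/[C@H]2C=C3C(C)(C)C[C@H](O[Si](C)(C)C(C)(C)C)C[C@@]3(C)O2)[Ti](OC(C)C)(OC(C)C)C(=C1)[C@@]1(O[Si](C)(C)C)C(C)(C)C[C@H](O[Si](C)(C)C)C[C@@]1(C)O[Si](C)(C)C | intermediate
30 | tetrasilyl ether of the target | CC(/C=C/C=C(C)/C=C/[C@@]1(O[Si](C)(C)C)C(C)(C)C[C@H](O[Si](C)(C)C)C[C@@]1(C)O[Si](C)(C)C)=C\C=C\C=C(C)\C=C\C=C(/C)[C@H]1C=C2C(C)(C)C[C@H](O[Si](C)(C)C(C)(C)C)C[C@@]2(C)O1 | intermediate
31 | (3S,5R,6R,3'S,5'R,8'R)-5',8'-epoxy-5,6,5',8'-tetrahydro-β,β-carotene-3,5,6,3'-tetrol | CC(/C=C/C=C(C)/C=C/[C@@]1(O)C(C)(C)C[C@H](O)C[C@@]1(C)O)=C\C=C\C=C(C)\C=C\C=C(/C)[C@H]1C=C2C(C)(C)C[C@H](O)C[C@@]2(C)O1 | target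

**Totals**

Total step count: 20.
Longest linear sequence: 10 steps (1 → 2 → 4 → 12 → 14 → 15 → 16 → 17 → 27 → 30 → 31).

**Steps most likely to fail**

Step 19. Several things may go wrong:
- Insertion of the very hindered alkyne may be slow.
- The terminal alkyne may transfer its proton to the titanacyclopropene.
- The C6 silyloxy group may be lost from the titanacycle by beta-elimination.
- Titanium may wander onto the polyene.

The fallback sets out from 10 and 27 and replaces the reductive coupling by two separate hydrometalations and a Stille coupling. Hydrostannation of 10 (PdCl2(PPh3)2, Bu3SnH, THF) should give the (E)-vinylstannane F1, with tin on the unhindered C8. Syn hydrozirconation of 27 with Cp2Zr(H)Cl places zirconium on the methyl-bearing C9 (alkenylzirconocene F2). Iodinolysis at low temperature in the dark gives the (9E)-iodide F3. Stille coupling of F1 with F3 (Pd2(dba)3, AsPh3, NMP, rt) forms C8–C9 with retention on both partners and comes back to the route at 30.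

Step 9. Facial discrimination in the bromonium opening may be poor, or bromine may be taken up by the C9'=C10' alkene. The fallback sets out from 4 and moves the facial choice to reagent control through a C7' hydroxymethyl handle:
- Stille coupling with Bu3SnCH2OH (Pd(PPh3)4, LiCl) gives the ring allylic alcohol F4.
- Sharpless epoxidation (Ti(OiPr)4, D-(−)-diethyl tartrate, t-BuOOH) puts oxygen anti to OTBS and gives the epoxy alcohol F5.
- Parikh–Doering oxidation gives the epoxy aldehyde F6.
- Ohira–Bestmann homologation gives the ethynyl oxirane F7.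
- Sonogashira coupling with (E)-3-iodobut-2-en-1-ol F8 (hydrozirconation–iodination of but-2-yn-1-ol) comes back to the route at 14.

Step 11. The Lewis acidic gold salt may ionise the doubly allylic C8'–O bond, with erosion of the C8' configuration, or the vinylallene may undergo Nazarov-type cyclisation. The fallback sets out from 15 and closes ring C with a halonium ion instead of a metal. Iodoetherification (N-iodosuccinimide, NaHCO3, CH2Cl2, 0 °C) uses the same 5-endo attack of O-5' on C8' and leaves iodine on C7', giving the 7'-iodo-dihydrofuran F9. Hydrodeiodination (Bu3SnH, Pd(PPh3)4) comes back to the route at 16.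

**Further compounds**

F1 | step 19 | (E)-vinylstannane from 10 (Bu3Sn on C8) | CCCC[Sn](CCCC)(CCCC)/C=C/[C@@]1(O[Si](C)(C)C)C(C)(C)C[C@H](O[Si](C)(C)C)C[C@@]1(C)O[Si](C)(C)C
F2 | step 19 | (9E)-alkenylzirconocene chloride from 27 (Cp2ZrCl on C9) | Cl[Zr](C1C=CC=C1)(C1C=CC=C1)/C(C)=C/C=C/C(C)=C/C=C/C=C(C)/C=C/C=C(C)/[C@H]1C=C2C(C)(C)C[C@H](O[Si](C)(C)C(C)(C)C)C[C@@]2(C)O1
F3 | step 19 | (9E)-C29 heptaenyl iodide | I/C(C)=C/C=C/C(C)=C/C=C/C=C(C)/C=C/C=C(C)/[C@H]1C=C2C(C)(C)C[C@H](O[Si](C)(C)C(C)(C)C)C[C@@]2(C)O1
F4 | step 9 | [(4R)-4-(tert-butyldimethylsilyloxy)-2,6,6-trimethylcyclohex-1-en-1-yl]methanol | CC1=C(CO)C(C)(C)C[C@H](O[Si](C)(C)C(C)(C)C)C1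
F5 | step 9 | epoxy alcohol, oxirane oxygen trans to OTBS | OC[C@]12C(C)(C)C[C@H](O[Si](C)(C)C(C)(C)C)C[C@@]1(C)O2
F6 | step 9 | epoxy aldehyde | O=C[C@]12C(C)(C)C[C@H](O[Si](C)(C)C(C)(C)C)C[C@@]1(C)O2
F7 | step 9 | ethynyl oxirane | C#C[C@]12C(C)(C)C[C@H](O[Si](C)(C)C(C)(C)C)C[C@@]1(C)O2
F8 | step 9 | (E)-3-iodobut-2-en-1-ol | I/C(C)=C/CO
F9 | step 11 | 7'-iodo-dihydrofuran | OC/C=C(C)/[C@H]1C(I)=C2C(C)(C)C[C@H](O[Si](C)(C)C(C)(C)C)C[C@@]2(C)O1
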